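**Assumption:** labdane numbering is used; the target is (5S,9R,10S)-15-acetoxylabda-7,13E-dien-17-oic acid, which has the ring-fusion stereochemistry of commercial (−)-sclareol (5α-H, 9α-H, 10β-CH3).

**Retrosynthetic overview**
1. Target acid ⇐ C17 aldehyde ⇐ labda-7,13E-dien-15-yl acetate, by allylic C–H oxygenation of the C17 methyl (C17–O bond).
2. The 7,8-alkene of ring B ⇐ dehydration of the C8 tertiary alcohol of (13E)-15-acetoxylabd-13-en-8α-ol.
3. Key disconnection, the C15–O ester bond: primary allylic acetate ⇐ tertiary vinyl carbinol of (−)-sclareol plus acetic acid, by a 1,3-transpositional (SN2′) acetoxylation that also sets the 13E alkene.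
4. No ring is formed: rings A and B and the C5, C9 and C10 stereocentres come intact from (−)-sclareol; its C8 and C13 stereocentres are erased.

**Route**

Step 1
Reactants: 1 (−)-sclareol; 2 acetic acid
Product: 3 (13E)-15-acetoxylabd-13-en-8α-ol
Conditions: [Pd(μ-OAc){C5H3(4-iPr-oxazolin-2-yl)Co(C4Ph4)}]2 (COP-OAc dimer, C82H72Co2N2O6Pd2, 2.5 mol%, its enantiomer chosen for the 13E alkene), AcOH (5 equiv), 4 Å MS, CH2Cl2, 23 °C
Reagents that add atoms: acetic acid, CC(=O)O
Why: Proposed new method: a dehydrative SN2′ acetoxylation of a free tertiary vinyl carbinol by a chiral divalent-palladium palladacycle, in which the metal binds the vinyl group on the face syn to the coordinating C13 hydroxyl, acetate adds to the unhindered C15 terminus, and syn β-hydroxide elimination (Pd–OH + AcOH → Pd–OAc + H2O) forms the 13,14-alkene, so that for the fixed 13R centre the geometry depends only on which π-face of C14 the metal takes (Re face, side chain "outside", methyl "inside", gives 13E), a choice the selected catalyst enantiomer is expected to make in the matched sense, while the bulky palladacycle should not re-engage the trisubstituted product alkene and no allyl cation is formed that the C8 hydroxyl could trap as manoyl oxide; the closest known reactions are the Overman-type [3,3] shift of allylic acetates with PdCl2(MeCN)2, the SN2′ esterification of allylic trichloroacetimidates with carboxylic acids by this palladacycle family, and hydroxyl-leaving SN2′ etherifications with PdCl2(MeCN)2.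

Step 2
Reactants: 3 (13E)-15-acetoxylabd-13-en-8α-ol
Product: 5 labda-7,13E-dien-15-yl acetate, via sulfamate ester 4 (not isolated)
Conditions: Burgess reagent (MeO2CN(−)SO2N(+)Et3, 2.0 equiv), PhH, 23 → 50 °C
Reagents that add atoms: none
Why: Burgess dehydration: the tertiary sulfamate ionises to a tight ion pair and the sulfamate anion on the α face removes the aligned axial 7α-hydrogen (E1-like syn elimination), so the trisubstituted ring B alkene is expected as the main isomer (roughly 3:1 over the Δ8(17) and Δ8(9) isomers, which are removed on AgNO3-silica), while the allylic acetate and the 13E alkene are inert to these neutral conditions and no stereocentre is created.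

Step 3
Reactants: 5 labda-7,13E-dien-15-yl acetate
Product: 7 15-acetoxylabda-7,13E-dien-17-al, via allylic alcohol 6 (not isolated)
Conditions: SeO2 (1.3 equiv), 1,4-dioxane, 80 °C
Reagents that add atoms: selenium dioxide, O=[Se]=O
Why: Riley allylic oxidation: the ene reaction places selenium on C7 and takes hydrogen from the C17 methyl at the more substituted alkene terminus (CH3 is preferred over the hindered C9 methine), the [2,3] shift delivers oxygen to C17 and restores the 7,8-alkene, and the primary allylic alcohol is oxidised on to the enal in the same pot, whereas the 13,14-alkene is deactivated by its allylic acetate (as in geranyl acetate) and no stereocentre is touched.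

Step 4
Reactants: 7 15-acetoxylabda-7,13E-dien-17-al
Product: 8 15-acetoxylabda-7,13E-dien-17-oic acid (target)
Conditions: NaClO2, NaH2PO4, 2-methyl-2-butene, t-BuOH/H2O, 0 → 23 °C
Reagents that add atoms: sodium chlorite, [Na+].[O-]Cl=O
Why: Pinnick oxidation: chlorous acid adds to the aldehyde and fragments to the carboxylic acid near pH 4, 2-methyl-2-butene scavenges HOCl so neither alkene is chlorinated, and the acetate, both alkenes and the C9 stereocentre are left unchanged.

**Compound list**
1 | (−)-sclareol, (13R)-labd-14-ene-8α,13-diol | C=C[C@](C)(O)CC[C@H]1[C@](C)(O)CC[C@H]2C(C)(C)CCC[C@]12C | starting material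
2 | acetic acid | CC(=O)O | starting material
3 | (13E)-15-acetoxylabd-13-en-8α-ol (8α-OH, 8β-CH3) | CC(=O)OC/C=C(\C)CC[C@H]1[C@](C)(O)CC[C@H]2C(C)(C)CCC[C@]12C | intermediate
4 | triethylammonium salt of the 8α-O-[N-(methoxycarbonyl)sulfamate] of 3 | CC(=O)OC/C=C(\C)CC[C@H]1[C@](C)(OS(=O)(=O)[N-]C(=O)OC)CC[C@H]2C(C)(C)CCC[C@]12C.CC[NH+](CC)CC | intermediate
5 | labda-7,13E-dien-15-yl acetate | CC(=O)OC/C=C(\C)CC[C@H]1C(C)=CC[C@H]2C(C)(C)CCC[C@]12C | intermediate
6 | 17-hydroxylabda-7,13E-dien-15-yl acetate | CC(=O)OC/C=C(\C)CC[C@H]1C(CO)=CC[C@H]2C(C)(C)CCC[C@]12C | intermediate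
7 | 15-acetoxylabda-7,13E-dien-17-al | CC(=O)OC/C=C(\C)CC[C@H]1C(C=O)=CC[C@H]2C(C)(C)CCC[C@]12C | intermediate
8 | (5S,9R,10S)-15-acetoxylabda-7,13E-dien-17-oic acid | CC(=O)OC/C=C(\C)CC[C@H]1C(C(=O)O)=CC[C@H]2C(C)(C)CCC[C@]12C | target

**Step count and risks**
Total steps: 4. Longest linear sequence: 4.

Three steps most likely to fail:

Step 1 (the proposed new reaction). The palladacycle may not turn over with hydroxide as the leaving group, or it may distinguish the π-faces poorly and also give the 13Z isomer; comparing the two catalyst enantiomers is the first check, and residual 13Z isomer is removed on AgNO3-silica. The fallback uses known chemistry and sets out from 1. AcCl/PhNMe2 (CH2Cl2, 0 → 23 °C) gives sclareol diacetate F1. PdCl2(MeCN)2 (5 mol%, THF, 23 °C) shifts the tertiary allylic acetate by the [3,3] ester rearrangement to (13E)-labd-13-ene-8α,15-diyl diacetate F2, as an E-rich mixture. KOH/MeOH at reflux gives (13E)-labd-13-ene-8α,15-diol F3. Ac2O/pyridine at 0 °C acetylates only the primary hydroxyl and, after removal of the 13Z isomer on AgNO3-silica, comes back to the route at 3.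

Step 2 (regiochemistry of the dehydration). The Δ8(17) and Δ8(9) isomers may form in larger amounts than expected. The fallback sets out from 3. SOCl2/pyridine (CH2Cl2, −78 °C) eliminates anti toward the methyl group and gives mainly the exocyclic alkene (13E)-labda-8(17),13-dien-15-yl acetate F4. Hydrogen-atom-transfer isomerisation with CoCl(C36H52N2O2) (the chloride of the cobalt complex of N,N′-bis(3,5-di-tert-butylsalicylidene)-1,2-cyclohexanediamine, 3 mol%) and PhSiH3 in benzene then moves the 1,1-disubstituted double bond into ring B, with hydrogen removed from the less hindered C7, and comes back at 5.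

Step 3 (allylic oxidation). Yield may be modest, with over-oxidation at C9 of the enal or attack on the side chain. The fallback sets out from 5. mCPBA (1.0 equiv, NaHCO3, CH2Cl2, −20 °C) epoxidises the electron-richer ring alkene from the α face to 7α,8α-epoxy-(13E)-labd-13-en-15-yl acetate F5. Cp2TiCl (from Cp2TiCl2 and Mn, THF) opens the epoxide homolytically at C8 and gives the exocyclic allylic alcohol 7α-hydroxy-(13E)-labda-8(17),13-dien-15-yl acetate F6. Ph3SiOReO3 (2 mol%, Et2O, −50 → 0 °C) transposes the hydroxyl 1,3 to C17, toward the trisubstituted ring alkene, giving the primary allylic alcohol 6, here isolated. MnO2 (CH2Cl2) oxidises 6 and the sequence comes back at 7.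

**Further compounds**
F1 | step 1 | sclareol diacetate, (13R)-labd-14-ene-8α,13-diyl diacetate | C=C[C@](C)(OC(C)=O)CC[C@H]1[C@](C)(OC(C)=O)CC[C@H]2C(C)(C)CCC[C@]12C
F2 | step 1 | (13E)-labd-13-ene-8α,15-diyl diacetate | CC(=O)OC/C=C(\C)CC[C@H]1[C@](C)(OC(C)=O)CC[C@H]2C(C)(C)CCC[C@]12C
F3 | step 1 | (13E)-labd-13-ene-8α,15-diol | OC/C=C(\C)CC[C@H]1[C@](C)(O)CC[C@H]2C(C)(C)CCC[C@]12C
F4 | step 2 | (13E)-labda-8(17),13-dien-15-yl acetate | CC(=O)OC/C=C(\C)CC[C@H]1C(=C)CC[C@H]2C(C)(C)CCC[C@]12C
F5 | step 3 | 7α,8α-epoxy-(13E)-labd-13-en-15-yl acetate | CC(=O)OC/C=C(\C)CC[C@H]1[C@]3(C)O[C@@H]3C[C@H]2C(C)(C)CCC[C@]12C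
F6 | step 3 | 7α-hydroxy-(13E)-labda-8(17),13-dien-15-yl acetate | CC(=O)OC/C=C(\C)CC[C@H]1C(=C)[C@H](O)C[C@H]2C(C)(C)CCC[C@]12C
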